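**Assumptions.** (S)-Proline gives the (S)-angular methyl, as in the parent Wieland–Miescher ketone. N-Methoxy-N-methylacrylamide, 5-bromopent-1-ene, 2-methylcyclohexane-1,3-dione and methyl 4-hydroxy-3-iodobenzoate are commercial.

**Retrosynthetic overview**
1. Jaspic acid ⇒ Pd-catalysed reductive arylation of the diene 14 (exocyclic C9=CH2 with Δ7) by aryl iodide 16. This forms the C11–aryl bond and sets C9–H, with the ester and acetate removed last.
2. Diene 14 ⇐ enone 13 (Wittig) ⇐ trans-decalone 11 (α-methylation, then IBX dehydrogenation).
3. Decalone 11 ⇐ ketal 8 by Stork reductive methylation (builds C4 quaternary and C5–H) and Wolff–Kishner (removes the C3 ketone).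
4. Ketal 8 ⇐ organocatalytic desymmetrizing Robinson annulation (sets C10) of 2-methylcyclohexane-1,3-dione with vinyl ketone 3. Ring B (the dione ring) is present from the start, ring A forms in the annulation, and ring B is decorated last (C8-Me, Δ7, C9-CH2Ar).

**Route**

**Step 1**
Reactants: 1 (5-bromopent-1-ene); 2 (N-methoxy-N-methylacrylamide)
Product: 3 (octa-1,7-dien-3-one)
Conditions: (a) Mg, THF, 40 °C (Grignard from 1); (b) 2, THF, −78 → −40 °C; NH4Cl(aq)
Reagents that add atoms: none (Mg only converts 1 to its Grignard; the pentenyl group comes from 1)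
Why: Weinreb-type acylation by the pent-4-enyl Grignard stops at the vinyl ketone because the chelated intermediate resists over-addition, and it carries the alkenyl arm destined for C4.

**Step 2**
Reactants: 3; 4 (2-methylcyclohexane-1,3-dione)
Product: 5 (2-methyl-2-(3-oxooct-7-en-1-yl)cyclohexane-1,3-dione)
Conditions: Et3N (10 mol%), neat, 50 °C
Reagents that add atoms: none
Why: Michael addition of the acidic dione C2–H to the vinyl ketone gives the achiral, prochiral triketone.

**Step 3**
Reactants: 5
Product: 6 ((S)-5-(but-3-en-1-yl)-8a-methyl-3,4,8,8a-tetrahydronaphthalene-1,6(2H,7H)-dione)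
Conditions: (S)-proline (35 mol%), DMF, 25 °C, 48 h; then p-TsOH (cat.), PhMe, 60 °C
Reagents that add atoms: none
Why: Organocatalytic Robinson annulation (Hajos–Parrish/Wieland–Miescher type): the enamine of the chain ketone attacks one of the two enantiotopic ring carbonyls, setting C10 as (S) (10β-Me). Dehydration then gives the conjugated enone bearing the C4 arm.

**Step 4**
Reactants: 6
Product: 7 (enone 6 with the arm converted to 4-methylpent-3-en-1-yl)
Conditions: Hoveyda–Grubbs II (5 mol%), 2-methylbut-2-ene (20 equiv), CH2Cl2, 40 °C
Reagents that add atoms: 2-methylbut-2-ene, CC=C(C)C (supplies the CMe2 terminus; propene is lost)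
Why: Cross-metathesis converts the terminal vinyl group into the prenyl-type trisubstituted alkene present in the target, leaving the hindered tetrasubstituted enone untouched.

**Step 5**
Reactants: 7
Product: 8 (C9 ethylene ketal of 7; C3 enone retained)
Conditions: (CH2OH)2, p-TsOH (cat.), PhH, 23 °C
Reagents that add atoms: ethylene glycol, OCCO
Why: Ketalization is chemoselective for the saturated C9 ketone over the conjugated, α-substituted enone; it protects C9 from Li/NH3.

**Step 6**
Reactants: 8
Product: 9 (C3 ketone; C4 quaternary with 4α-Me and 4β-homoprenyl; 5α-H; 10β-Me; C9 ketal)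
Conditions: Li, NH3(l)/THF, −78 °C; then MeI, −78 → 0 °C
Reagents that add atoms: iodomethane, CI
Why: Stork reductive alkylation. β-Protonation of the radical anion gives the trans ring fusion (5α-H anti to 10β-Me), and the regiodefined C3/C4 enolate is methylated from the α face, anti to the axial 10β-Me and equatorial-like. This places Me at 4α and leaves the pre-existing homoprenyl arm axial at 4β, which is the target configuration.

**Step 7**
Reactants: 9
Product: 10 (C3 methylene; ketal retained)
Conditions: N2H4·H2O, KOH, diethylene glycol, 140 → 200 °C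
Reagents that add atoms: none
Why: Huang–Minlon Wolff–Kishner removes the C3 carbonyl. The ketal, the trisubstituted alkene and all stereocentres survive.

**Step 8**
Reactants: 10
Product: 11 (trans-decalone, C9 ketone, C3 = CH2)
Conditions: PPTS (0.3 equiv), acetone/H2O (10:1), 60 °C
Reagents that add atoms: water, O
Why: Mild acid hydrolysis of the ketal; no α-stereocentre is epimerizable (C10 is quaternary).

**Step 9**
Reactants: 11
Product: 12 (8-methyl-C9-ketone; C8 epimers, both converge in Step 10)
Conditions: LDA, THF, −78 °C; then MeI, −78 → 0 °C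
Reagents that add atoms: iodomethane, CI
Why: Enolization can only occur toward C8 (C10 is quaternary), so α-methylation installs the C8 methyl regiospecifically.

**Step 10**
Reactants: 12
Product: 13 (C9 enone with C8(Me)=C7)
Conditions: IBX (1.5 equiv), DMSO, 70 °C
Reagents that add atoms: none
Why: IBX (Nicolaou) dehydrogenation of the ketone toward the only enolizable side gives the trisubstituted Δ7 enone, which fixes the alkene position of the target.

**Step 11**
Reactants: 13
Product: 14 (diene: exocyclic C9=CH2 conjugated to C8(Me)=C7)
Conditions: Ph3PCH3Br, KOt-Bu, PhMe, 90 °C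
Reagents that add atoms: methyltriphenylphosphonium bromide, C[P+](c1ccccc1)(c1ccccc1)c1ccccc1.[Br-] (supplies CH2)
Why: Wittig methylenation of the hindered enone carbonyl gives the s-trans cross-conjugated diene that sets up the key coupling.

**Step 12**
Reactants: 15 (methyl 4-hydroxy-3-iodobenzoate)
Product: 16 (methyl 4-acetoxy-3-iodobenzoate)
Conditions: Ac2O, pyridine, DMAP (cat.), CH2Cl2, 23 °C
Reagents that add atoms: acetic anhydride, CC(=O)OC(C)=O
Why: Acetylation masks the phenol so that it cannot trap the π-allyl-Pd intermediate in the next step (o-iodophenol heteroannulation).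

**Step 13**
Reactants: 14; 16
Product: 17 (methyl 4-acetoxy-3-{[(9β-H-α…)methyl]}benzoate, i.e. the coupled Δ7 product with 9α-H/9β-CH2Ar)
Conditions: Pd(OAc)2 (5 mol%), P(o-Tol)3 (10 mol%), HCO2Na (3 equiv), n-Bu4NCl, DMF, 70 °C
Reagents that add atoms: none (formate delivers only H)
Why: Proposed new method: the Ar–Pd species adds across the less hindered terminal C9=C11 bond of the s-trans diene to give Ar–C11H2 and an η3-allyl Pd on C9–C8–C7 on the α face, anti to the axial 10β-Me; formate then gives Pd–H, which is delivered syn to Pd to the more substituted terminus C9, as in Tsuji formate reduction of allyl systems. This sets 9α-H/9β-CH2Ar and keeps the Δ7 trisubstituted alkene; the closest known reactions are the reductive Heck reaction and Pd-catalysed hydroarylation of 1,3-dienes, here applied to a hindered terpenoid diene next to a quaternary centre.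

**Step 14**
Reactants: 17
Product: 18 (jaspic acid)
Conditions: LiOH·H2O (10 equiv), THF/MeOH/H2O (3:1:1), 60 °C; then 1 M HCl to pH 3
Reagents that add atoms: water/hydroxide, O
Why: Saponification removes the methyl ester and the phenyl acetate in one operation; the alkenes and all stereocentres are unaffected.

**Compound list**

1 | 5-bromopent-1-ene | BrCCCC=C | starting material
2 | N-methoxy-N-methylacrylamide | C=CC(=O)N(C)OC | starting material
3 | octa-1,7-dien-3-one | C=CC(=O)CCCC=C | intermediate
4 | 2-methylcyclohexane-1,3-dione | CC1C(=O)CCCC1=O | starting material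
5 | 2-methyl-2-(3-oxooct-7-en-1-yl)cyclohexane-1,3-dione | CC1(CCC(=O)CCCC=C)C(=O)CCCC1=O | intermediate
6 | (S)-4-(but-3-enyl)-10β-methyl Wieland–Miescher-type enone | O=C1CC[C@]2(C)C(=O)CCCC2=C1CCC=C | intermediate
7 | (S)-enone with 4-methylpent-3-enyl arm | O=C1CC[C@]2(C)C(=O)CCCC2=C1CCC=C(C)C | intermediate
8 | C9 ethylene ketal of 7 | O=C1CC[C@]2(C)C3(OCCO3)CCCC2=C1CCC=C(C)C | intermediate
9 | trans-decalone: 4α-Me, 4β-homoprenyl, 5α-H, 10β-Me, C3 ketone, C9 ketal | CC(C)=CCC[C@@]1(C)C(=O)CC[C@]2(C)C3(OCCO3)CCC[C@@H]12 | intermediate
10 | C3-deoxygenated ketal | CC(C)=CCC[C@@]1(C)CCC[C@]2(C)C3(OCCO3)CCC[C@@H]12 | intermediate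
11 | trans-decalone (C9 ketone) | CC(C)=CCC[C@@]1(C)CCC[C@]2(C)C(=O)CCC[C@@H]12 | intermediate
12 | 8-methyl-C9-ketone (C8 epimeric mixture) | CC(C)=CCC[C@@]1(C)CCC[C@]2(C)C(=O)C(C)CC[C@@H]12 | intermediate
13 | Δ7-C9 enone | CC(C)=CCC[C@@]1(C)CCC[C@]2(C)C(=O)C(C)=CC[C@@H]12 | intermediate
14 | 9-methylene-Δ7 diene | CC(C)=CCC[C@@]1(C)CCC[C@]2(C)C(=C)C(C)=CC[C@@H]12 | intermediate
15 | methyl 4-hydroxy-3-iodobenzoate | COC(=O)c1ccc(O)c(I)c1 | starting material
16 | methyl 4-acetoxy-3-iodobenzoate | COC(=O)c1ccc(OC(C)=O)c(I)c1 | intermediate
17 | methyl 4-acetoxy-3-(Δ7-decalinylmethyl)benzoate | CC(C)=CCC[C@@]1(C)CCC[C@]2(C)[C@@H](Cc3cc(C(=O)OC)ccc3OC(C)=O)C(C)=CC[C@@H]12 | intermediate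
18 | jaspic acid | CC(C)=CCC[C@@]1(C)CCC[C@]2(C)[C@@H](Cc3cc(C(=O)O)ccc3O)C(C)=CC[C@@H]12 | target

**Total step count:** 14 steps. **Longest linear sequence:** 13 steps (1 → 2 → 3 → 4 → 5 → 6 → 7 → 8 → 9 → 10 → 11 → 13 → 14); the acetylation (Step 12) is a parallel branch.

**Three steps most likely to fail**
1. **Step 13 (proposed new Pd reductive arylation).** It may give the wrong hydride regiochemistry (C7 instead of C9, producing Δ8(9)), Heck β-H elimination, or ArI hydrodehalogenation.
   - Fallback: convert enone 13 to the spiro-epoxide with a Corey–Chaykovsky sulfur ylide, then Pd/HCO2NH4 Tsuji hydrogenolysis to the Δ7 9β-CH2OH. If C9 needs correcting, oxidize to the aldehyde, epimerize with DBU and reduce back. Then convert to the iodide and run a Negishi coupling with the arylzinc from 16 (Pd-PEPPSI).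
2. **Step 6 (Stork reductive methylation).** The C4 diastereoselectivity (α-face attack leaving the β-axial arm) may be poor.
   - Fallback: hydrazone-controlled alkylation. Make the 4α-chain 3-ketone by reductive alkylation of the 4-unsubstituted enone with homoprenyl iodide, convert it to the SAMP/RAMP hydrazone, and methylate with auxiliary-directed Enders alkylation to set the quaternary C4.
3. **Step 3 (asymmetric Robinson with the α′-substituted vinyl ketone).** It may give low ee or stall at the ketol.
   - Fallback: make (S)-Wieland–Miescher ketone by the known proline-catalysed annulation with methyl vinyl ketone (>95% ee). Install the C4 arm by Stork reductive alkylation (4α-arm), then re-enolize toward C4 and methylate from the α face (tBuOK/MeI). This leaves the arm at 4β.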